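**Plan**

1. Numbering: indane C1 (carries the exocyclic carbon C8), C2, C3; ring A is C3a–C7a, ring B is C1–C2–C3–C3a–C7a. The target is the all-cis (1R,2R,3R) isomer.
2. Retrosynthesis: the six O–H groups go back to O–Me; C8=O and C1–H go back to an exocyclic C1=C8 alkene (hydroboration–oxidation, then oxidation). The ring B bond C2–C3 is then cut (carbene C–H insertion), followed by C3=N, C1–C7a (Suzuki), C3–C3a (Friedel–Crafts) and the C2–alkyne bond.
3. Enabling feature: C3 is a diarylmethine on ring A, and a carbene at C3 lies 1,5 (through C3a, C7a, C1) to the C2–H bond, which is benzylic to the 3,5-dimethoxyphenyl ring and allylic to C1=C8.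
4. Forward: ketone 3 (ring A plus C3) and alkenylboronate 8 (C8–C1–C2) are made separately and joined at C1–C7a. The ketone becomes the hydrazone, and ring B, the only ring formed, closes in step 6.
5. Stereochemistry: C2 and C3 (cis) come from the chiral dirhodium carboxylate in the insertion; C1 comes from syn hydroboration on the face away from both aryl groups; the E alkene comes from syn Cu–B addition to the alkyne and a stereoretentive coupling.

Key step: step 6

Assumption: Rh2(R-PTAD)4, dirhodium tetrakis[(R)-(1-adamantyl)(N-phthalimido)acetate], is taken as the catalyst antipode that leads to (2S,3R)-12; if the sense of induction on this substrate is the opposite one, Rh2(S-PTAD)4 is used.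
Remark: the C=N geometry of hydrazone 10 is of no consequence, because it is lost in the diazo compound.

**Route**

Step 1
Reactants: 1 1-bromo-3,5-dimethoxybenzene; 2 4-methoxybenzoyl chloride
Product: 3 (2-bromo-4,6-dimethoxyphenyl)(4-methoxyphenyl)methanone
Conditions: AlCl3 (1.2 equiv), CH2Cl2, 0 °C
Reagents that add atoms: none
Why: Friedel–Crafts aroylation in which the acylium ion should attack 1 at the position para to one methoxy group and ortho to the other (next to bromine), which is less encumbered than the position between the two methoxy groups, while the low temperature keeps the ortho methoxy group from being cleaved.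

Step 2
Reactants: 4 4-ethynylanisole; 5 3,5-dimethoxybenzyl bromide
Product: 7 1,3-dimethoxy-5-[3-(4-methoxyphenyl)prop-2-yn-1-yl]benzene, via alkynylmagnesium bromide 6 (not isolated)
Conditions: EtMgBr, THF, 0 °C to rt; then CuBr (10 mol%), 5, THF, 60 °C
Reagents that add atoms: none
Why: Deprotonation of the terminal alkyne followed by copper-catalysed alkynyl–benzyl cross-coupling of the alkynyl Grignard reagent with the benzylic bromide, run without added base so that the 1,3-diarylpropyne should not isomerise to the allene.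

Step 3
Reactants: 7 1,3-dimethoxy-5-[3-(4-methoxyphenyl)prop-2-yn-1-yl]benzene
Product: 8 2-[(Z)-3-(3,5-dimethoxyphenyl)-1-(4-methoxyphenyl)prop-1-en-2-yl]-4,4,5,5-tetramethyl-1,3,2-dioxaborolane (H and boron cis; anisyl and benzyl groups cis)
Conditions: CuCl (5 mol%), Xantphos (5 mol%), NaOtBu (10 mol%), B2pin2, MeOH (2 equiv), THF, rt
Reagents that add atoms: bis(pinacolato)diboron, CC1(C)OB(OC1(C)C)B1OC(C)(C)C(C)(C)O1
Why: Copper-catalysed formal hydroboration of an internal aryl alkyl alkyne, in which syn borylcupration places copper on the aryl-bearing carbon and boron on the benzyl-bearing carbon and methanol protonates the alkenylcopper with retention.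

Step 4
Reactants: 3 (2-bromo-4,6-dimethoxyphenyl)(4-methoxyphenyl)methanone; 8 the (Z)-alkenylboronate
Product: 9 [2-[(E)-3-(3,5-dimethoxyphenyl)-1-(4-methoxyphenyl)prop-1-en-2-yl]-4,6-dimethoxyphenyl](4-methoxyphenyl)methanone (ring A trans to the anisyl group)
Conditions: Pd(OAc)2 (5 mol%), SPhos (10 mol%), K3PO4, toluene/H2O 10:1, 90 °C
Reagents that add atoms: none
Why: Suzuki–Miyaura coupling with retention of alkene geometry (the change from Z to E is only a matter of substituent ranking), the oxidative addition being eased by the ortho aroyl group and the biarylphosphine coping with the alpha-branched alkenylboronate.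

Step 5
Reactants: 9 the alkenyl diaryl ketone
Product: 10 [2-[(E)-3-(3,5-dimethoxyphenyl)-1-(4-methoxyphenyl)prop-1-en-2-yl]-4,6-dimethoxyphenyl](4-methoxyphenyl)methanone hydrazone (drawn with NH2 syn to ring A)
Conditions: N2H4·H2O (30 equiv), AcOH (cat.), n-BuOH, 110 °C, sealed tube, argon
Reagents that add atoms: hydrazine (used as the monohydrate), NN
Why: Hydrazone condensation, pushed with excess hydrazine, acid catalysis and heat because the carbonyl group is flanked by two ortho substituents and bears an electron-rich aryl group, and run without air so that no diimide reduces the alkene.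

Step 6
Reactants: 10 the hydrazone
Product: 12 (2S,3R)-2-(3,5-dimethoxyphenyl)-4,6-dimethoxy-1-[(E)-4-methoxybenzylidene]-3-(4-methoxyphenyl)indane (2,3-cis), via diaryldiazomethane 11 (not isolated)
Conditions: MnO2 (8 equiv), CH2Cl2, 0 °C, dark; cold filtration; then Rh2(R-PTAD)4 (1 mol%), CH2Cl2, −20 to 0 °C
Reagents that add atoms: none
Why: Proposed new method: MnO2 dehydrogenates the hydrazone to diazo compound 11, which loses N2 on the dirhodium tetracarboxylate to give an electrophilic diaryl (donor/donor) rhodium carbene at C3, and hydride-like transfer from C2 with C2–C3 bond formation should then occur in one three-centre event with retention at C2. The closest known reactions are the dirhodium-catalysed enantioselective 1,5 C–H insertions of hydrazone-derived diaryl carbenes that give cis-2,3-disubstituted dihydrobenzofurans (including allylic O–CH2 sites) and cis-1,2-diarylindanes across a saturated two-carbon tether; what is new is the sp2 tether atom C1, so that the C–H bond is allylic to an alkene lying inside the tether. Ring B closes by a 1,5-insertion through a five-membered transition state (C3, C3a, C7a, C1, C2), which leaves the alkene exocyclic. C2 and C3 are set together: the compact transition state places the two aryl groups cis under kinetic control, and the chiral carboxylate ligands of Rh2(R-PTAD)4 choose the absolute sense. The step must prefer the C2–H bond over the C4 methoxy C–H bonds, over attack of the carbene on C8 (indene formation), over closure of a transposed allyl cation at C8, and over 1,7-electrocyclisation or azine formation of 11. The doubly activated (benzylic and allylic) C2–H bond, the twist of the alkene out of the plane of ring A, the strain of a cyclopropane fused to a four-membered ring, and generation of 11 in the cold with immediate transfer onto the catalyst are what should favour the wanted path.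

Step 7
Reactants: 12 the 2,3-cis benzylidene indane
Product: 14 (R)-[(1R,2R,3R)-2-(3,5-dimethoxyphenyl)-4,6-dimethoxy-3-(4-methoxyphenyl)-2,3-dihydro-1H-inden-1-yl](4-methoxyphenyl)methanol (all-cis on ring B), via alkylborane 13 (not isolated)
Conditions: BH3·THF (3 equiv), THF, 0 °C to rt; then NaOH, H2O2, 0 °C to rt
Reagents that add atoms: hydrogen peroxide, OO (oxygen of 14); borane–tetrahydrofuran, B.C1CCOC1 (boron of 13 only)
Why: Brown hydroboration–oxidation in which boron should add to the less substituted C8 and hydrogen to C1, syn and from the face opposite the C2 and C3 aryl groups, so that the C1 side chain ends up cis to both aryl groups, and the C–B bond is oxidised with retention.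

Step 8
Reactants: 14 the carbinol
Product: 15 [(1R,2R,3R)-2-(3,5-dimethoxyphenyl)-4,6-dimethoxy-3-(4-methoxyphenyl)-2,3-dihydro-1H-inden-1-yl](4-methoxyphenyl)methanone
Conditions: Dess–Martin periodinane (1.5 equiv), CH2Cl2, 0 °C to rt
Reagents that add atoms: none
Why: Dess–Martin oxidation of the secondary benzylic alcohol under nearly neutral conditions, chosen so that the epimerisable all-cis C1 centre next to the new ketone is not equilibrated; the C8 stereocentre is removed.

Step 9
Reactants: 15 the hexamethyl ether ketone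
Product: 16 (4-hydroxyphenyl)[(1R,2R,3R)-2-(3,5-dihydroxyphenyl)-4,6-dihydroxy-3-(4-hydroxyphenyl)-2,3-dihydro-1H-inden-1-yl]methanone
Conditions: BBr3 (15 equiv), CH2Cl2, −78 to 0 °C; then H2O, 0 °C
Reagents that add atoms: none
Why: Lewis acid-mediated cleavage of the six aryl methyl ethers, started cold and kept at or below 0 °C so that C1 should not epimerise and the cis resorcinol ring should not add to the activated ketone.

**Compound list**

1 | 1-bromo-3,5-dimethoxybenzene | COc1cc(Br)cc(OC)c1 | starting material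
2 | 4-methoxybenzoyl chloride | COc1ccc(C(=O)Cl)cc1 | starting material
3 | (2-bromo-4,6-dimethoxyphenyl)(4-methoxyphenyl)methanone | COc1ccc(cc1)C(=O)c1c(Br)cc(OC)cc1OC | intermediate
4 | 4-ethynylanisole | COc1ccc(C#C)cc1 | starting material
5 | 3,5-dimethoxybenzyl bromide | COc1cc(CBr)cc(OC)c1 | starting material
6 | [(4-methoxyphenyl)ethynyl]magnesium bromide | COc1ccc(C#C[Mg]Br)cc1 | intermediate (not isolated)
7 | 1,3-dimethoxy-5-[3-(4-methoxyphenyl)prop-2-yn-1-yl]benzene | COc1ccc(C#CCc2cc(OC)cc(OC)c2)cc1 | intermediate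
8 | 2-[(Z)-3-(3,5-dimethoxyphenyl)-1-(4-methoxyphenyl)prop-1-en-2-yl]-4,4,5,5-tetramethyl-1,3,2-dioxaborolane | COc1ccc(/C=C(\Cc2cc(OC)cc(OC)c2)B2OC(C)(C)C(C)(C)O2)cc1 | intermediate
9 | [2-[(E)-3-(3,5-dimethoxyphenyl)-1-(4-methoxyphenyl)prop-1-en-2-yl]-4,6-dimethoxyphenyl](4-methoxyphenyl)methanone | COc1ccc(/C=C(\Cc2cc(OC)cc(OC)c2)c2cc(OC)cc(OC)c2C(=O)c2ccc(OC)cc2)cc1 | intermediate
10 | hydrazone of 9 (C=N geometry immaterial) | N/N=C(/c1ccc(OC)cc1)c1c(OC)cc(OC)cc1/C(Cc1cc(OC)cc(OC)c1)=C/c1ccc(OC)cc1 | intermediate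
11 | 2-[diazo(4-methoxyphenyl)methyl]-1-[(E)-3-(3,5-dimethoxyphenyl)-1-(4-methoxyphenyl)prop-1-en-2-yl]-3,5-dimethoxybenzene | [N-]=[N+]=C(c1ccc(OC)cc1)c1c(OC)cc(OC)cc1/C(Cc1cc(OC)cc(OC)c1)=C/c1ccc(OC)cc1 | intermediate (not isolated)
12 | (2S,3R)-2-(3,5-dimethoxyphenyl)-4,6-dimethoxy-1-[(E)-4-methoxybenzylidene]-3-(4-methoxyphenyl)indane | COc1ccc(/C=C2/c3cc(OC)cc(OC)c3[C@@H](c3ccc(OC)cc3)[C@H]2c2cc(OC)cc(OC)c2)cc1 | intermediate
13 | [(R)-[(1R,2S,3R)-2-(3,5-dimethoxyphenyl)-4,6-dimethoxy-3-(4-methoxyphenyl)indan-1-yl](4-methoxyphenyl)methyl]borane | COc1ccc(cc1)[C@H](B)[C@H]1c2cc(OC)cc(OC)c2[C@@H](c2ccc(OC)cc2)[C@H]1c1cc(OC)cc(OC)c1 | intermediate (not isolated)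
14 | (R)-[(1R,2R,3R)-2-(3,5-dimethoxyphenyl)-4,6-dimethoxy-3-(4-methoxyphenyl)-2,3-dihydro-1H-inden-1-yl](4-methoxyphenyl)methanol | COc1ccc(cc1)[C@H](O)[C@H]1c2cc(OC)cc(OC)c2[C@@H](c2ccc(OC)cc2)[C@H]1c1cc(OC)cc(OC)c1 | intermediate
15 | [(1R,2R,3R)-2-(3,5-dimethoxyphenyl)-4,6-dimethoxy-3-(4-methoxyphenyl)-2,3-dihydro-1H-inden-1-yl](4-methoxyphenyl)methanone | COc1ccc(cc1)C(=O)[C@H]1c2cc(OC)cc(OC)c2[C@@H](c2ccc(OC)cc2)[C@H]1c1cc(OC)cc(OC)c1 | intermediate
16 | (4-hydroxyphenyl)[(1R,2R,3R)-2-(3,5-dihydroxyphenyl)-4,6-dihydroxy-3-(4-hydroxyphenyl)-2,3-dihydro-1H-inden-1-yl]methanone | O=C(c1ccc(O)cc1)[C@H]1c2cc(O)cc(O)c2[C@@H](c2ccc(O)cc2)[C@H]1c1cc(O)cc(O)c1 | target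

**Count and risks**

Total steps: 9. Longest linear sequence: 8 steps (steps 2, 3, 4, 5, 6, 7, 8, 9, from 4 and 5).

Most likely to fail:

1. Step 6 (labelled as a proposed new method). The diazo compound or the carbene may be diverted through the neighbouring alkene (electrocyclisation, attack of C8 on the carbene, allylic transposition during C–C bond formation), or the enantio- and diastereocontrol may be insufficient. Fallback with known reactions only, setting out from 9 and coming back at 12: the C2–C3 bond is made by an aldol condensation and both stereocentres by hydrogenation.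
   - Ozonolysis of 9 (O3, CH2Cl2/MeOH, −78 °C; Me2S) should cleave the alkene to 2-(3,5-dimethoxyphenyl)-1-[3,5-dimethoxy-2-(4-methoxybenzoyl)phenyl]ethanone F1.
   - KOH in ethanol should close ring B by intramolecular aldol condensation to 2-(3,5-dimethoxyphenyl)-4,6-dimethoxy-3-(4-methoxyphenyl)inden-1-one F2.
   - Corey–Bakshi–Shibata reduction (the Me-CBS antipode that gives the R carbinol, BH3·SMe2) should give (R)-2-(3,5-dimethoxyphenyl)-4,6-dimethoxy-3-(4-methoxyphenyl)-1H-inden-1-ol F3.
   - Hydroxyl-directed hydrogenation with [Ir(cod)(PCy3)(py)]PF6 and H2 in CH2Cl2 should add both hydrogens on the hydroxyl face and give (1S,2S,3R)-2-(3,5-dimethoxyphenyl)-4,6-dimethoxy-3-(4-methoxyphenyl)indan-1-ol F4.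
   - Dess–Martin oxidation should give (2S,3R)-2-(3,5-dimethoxyphenyl)-4,6-dimethoxy-3-(4-methoxyphenyl)indan-1-one F5.
   - Non-basic Petasis benzylidenation with Cp2Ti(CH2C6H4-4-OMe)2 (toluene, 55 °C) should return 12 without epimerising C2.

2. Step 5. Condensation at the shielded, electron-rich carbonyl group may stay incomplete, or azine formation may take over. Fallback from 9 back to 10: Lawesson's reagent (toluene, 90 °C) should convert the ketone into the far more electrophilic thioketone, [2-[(E)-3-(3,5-dimethoxyphenyl)-1-(4-methoxyphenyl)prop-1-en-2-yl]-4,6-dimethoxyphenyl](4-methoxyphenyl)methanethione F6, which should exchange sulfur for the hydrazone with N2H4·H2O in THF at room temperature to give 10.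

3. Step 9. C1 may epimerise via the boron-complexed ketone, or the cis resorcinol ring may add to the activated carbonyl group. Fallback from 12 back to 16: the methyl ethers are removed before the ketone exists and the phenols are carried as silyl ethers, so that the last step is nearly neutral.
   - BBr3 on 12 should give (2S,3R)-2-(3,5-dihydroxyphenyl)-1-[(E)-4-hydroxybenzylidene]-3-(4-hydroxyphenyl)indane-4,6-diol F7.
   - TBSCl and imidazole in DMF should give its hexakis(tert-butyldimethylsilyl) ether F8.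
   - BH3·THF should give the hexasilylated alkylborane F9 (not isolated), and NaBO3·4H2O should oxidise it to the hexasilylated (R)-carbinol F10.
   - Dess–Martin oxidation should give the hexasilylated all-cis ketone F11.
   - HF·pyridine in THF at 0 °C should release 16.

**Further compounds**

F1 | step 6 | 2-(3,5-dimethoxyphenyl)-1-[3,5-dimethoxy-2-(4-methoxybenzoyl)phenyl]ethanone | O=C(Cc1cc(OC)cc(OC)c1)c1cc(OC)cc(OC)c1C(=O)c1ccc(OC)cc1
F2 | step 6 | 2-(3,5-dimethoxyphenyl)-4,6-dimethoxy-3-(4-methoxyphenyl)-1H-inden-1-one | O=C1c2cc(OC)cc(OC)c2C(c2ccc(OC)cc2)=C1c1cc(OC)cc(OC)c1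
F3 | step 6 | (R)-2-(3,5-dimethoxyphenyl)-4,6-dimethoxy-3-(4-methoxyphenyl)-1H-inden-1-ol | O[C@@H]1c2cc(OC)cc(OC)c2C(c2ccc(OC)cc2)=C1c1cc(OC)cc(OC)c1
F4 | step 6 | (1S,2S,3R)-2-(3,5-dimethoxyphenyl)-4,6-dimethoxy-3-(4-methoxyphenyl)indan-1-ol | O[C@@H]1c2cc(OC)cc(OC)c2[C@@H](c2ccc(OC)cc2)[C@H]1c1cc(OC)cc(OC)c1
F5 | step 6 | (2S,3R)-2-(3,5-dimethoxyphenyl)-4,6-dimethoxy-3-(4-methoxyphenyl)indan-1-one | O=C1c2cc(OC)cc(OC)c2[C@@H](c2ccc(OC)cc2)[C@H]1c1cc(OC)cc(OC)c1
F6 | step 5 | [2-[(E)-3-(3,5-dimethoxyphenyl)-1-(4-methoxyphenyl)prop-1-en-2-yl]-4,6-dimethoxyphenyl](4-methoxyphenyl)methanethione | COc1ccc(/C=C(\Cc2cc(OC)cc(OC)c2)c2cc(OC)cc(OC)c2C(=S)c2ccc(OC)cc2)cc1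
F7 | step 9 | (2S,3R)-2-(3,5-dihydroxyphenyl)-1-[(E)-4-hydroxybenzylidene]-3-(4-hydroxyphenyl)indane-4,6-diol | Oc1ccc(/C=C2/c3cc(O)cc(O)c3[C@@H](c3ccc(O)cc3)[C@H]2c2cc(O)cc(O)c2)cc1
F8 | step 9 | hexakis(tert-butyldimethylsilyl) ether of F7 | CC(C)(C)[Si](C)(C)Oc1ccc(/C=C2/c3cc(O[Si](C)(C)C(C)(C)C)cc(O[Si](C)(C)C(C)(C)C)c3[C@@H](c3ccc(O[Si](C)(C)C(C)(C)C)cc3)[C@H]2c2cc(O[Si](C)(C)C(C)(C)C)cc(O[Si](C)(C)C(C)(C)C)c2)cc1
F9 | step 9 | hexasilylated alkylborane (BH2 on C8, all-cis ring B) | CC(C)(C)[Si](C)(C)Oc1ccc(cc1)[C@H](B)[C@H]1c2cc(O[Si](C)(C)C(C)(C)C)cc(O[Si](C)(C)C(C)(C)C)c2[C@@H](c2ccc(O[Si](C)(C)C(C)(C)C)cc2)[C@H]1c1cc(O[Si](C)(C)C(C)(C)C)cc(O[Si](C)(C)C(C)(C)C)c1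
F10 | step 9 | hexasilylated (R)-carbinol, (1R,2R,3R) ring B | CC(C)(C)[Si](C)(C)Oc1ccc(cc1)[C@H](O)[C@H]1c2cc(O[Si](C)(C)C(C)(C)C)cc(O[Si](C)(C)C(C)(C)C)c2[C@@H](c2ccc(O[Si](C)(C)C(C)(C)C)cc2)[C@H]1c1cc(O[Si](C)(C)C(C)(C)C)cc(O[Si](C)(C)C(C)(C)C)c1
F11 | step 9 | hexakis(tert-butyldimethylsilyl) ether of the target | CC(C)(C)[Si](C)(C)Oc1ccc(cc1)C(=O)[C@H]1c2cc(O[Si](C)(C)C(C)(C)C)cc(O[Si](C)(C)C(C)(C)C)c2[C@@H](c2ccc(O[Si](C)(C)C(C)(C)C)cc2)[C@H]1c1cc(O[Si](C)(C)C(C)(C)C)cc(O[Si](C)(C)C(C)(C)C)c1
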